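**Retrosynthetic overview**
1. Target ⇐ B‑alkyl Suzuki coupling of the vinyl macrocycle 18 with the (E)‑iodoalkenol 21 (side‑chain CH2–CH= bond).
2. 18 ⇐ desulfonylation of 17; the only ring (14‑membered) is closed by intramolecular α‑sulfonyl carbanion alkylation of an allylic chloride.
3. Open‑chain precursor ⇐ Zr‑carboalumination / Pd alkenyl–allyl coupling of alkyne 10 with nerol‑derived acetate 12 (builds the skipped Z,E‑diene).
4. 10 (both stereocentres) ⇐ chiral‑biphenol‑catalysed (E)‑crotylboration of the achiral β‑keto sulfone 3.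
5. 3 ⇐ methyl pent‑4‑ynoate + methyl phenyl sulfone; 12 ⇐ neryl acetate (SeO2).

Assumption: the sense of induction of the (R)‑biphenol catalyst in step 3 is taken by analogy with methyl ketones; the (S)‑catalyst is used instead if the first run gives ent‑10.

**Step 1**
Reactants: 1 methyl pent‑4‑ynoate; 2 methyl phenyl sulfone
Product: 3 1‑(phenylsulfonyl)hex‑5‑yn‑2‑one
Conditions: 2 (3.1 eq), n‑BuLi (3.1 eq), THF, −78 → 0 °C; then 1, −78 °C → rt; 1 M HCl
Reagents that add atoms: none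
Why: Claisen‑type acylation of lithiated methyl phenyl sulfone by the ester, the extra carbanion absorbing the acidic product and the alkyne C–H so that no over‑addition occurs.

**Step 2**
Reactants: 4 (E)‑but‑2‑ene; 5 triisopropyl borate
Product: 8 diisopropyl (E)‑but‑2‑en‑1‑ylboronate, via (E)‑crotylpotassium 6 (not isolated), via potassium crotyl(triisopropoxy)borate 7 (not isolated)
Conditions: n‑BuLi, KOt‑Bu, THF, −78 → −50 °C; 5, −78 °C; HCl/Et2O (1 eq); distil
Reagents that add atoms: none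
Why: Schlosser‑base allylic metalation gives configurationally stable (E)‑crotylpotassium below −50 °C, which is borylated and the ate complex protonated (standard crotylboronate synthesis).

**Step 3**
Reactants: 3 1‑(phenylsulfonyl)hex‑5‑yn‑2‑one; 8 diisopropyl (E)‑but‑2‑en‑1‑ylboronate
Product: 10 (3R,4R)‑3‑methyl‑4‑[(phenylsulfonyl)methyl]oct‑1‑en‑7‑yn‑4‑ol, via diisopropyl borate ester 9 (not isolated)
Conditions: 8 (1.5 eq), (R)‑3,3′‑dibromo‑BINOL (15 mol %), PhCF3–PhMe 3:1, −35 °C, 36 h; pH 7 buffer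
Reagents that add atoms: none
Why: Proposed new method: biphenol‑catalysed crotylboration, so far shown for methyl ketones, is applied to a β‑keto sulfone with two primary‑alkyl arms; the BINOL exchanges onto boron to give a more Lewis‑acidic chiral boronate that adds through a closed six‑membered chair (type I allylboration) in which the bulky CH2SO2Ph arm (its S=O able to accept a hydrogen bond from the catalyst OH) sits pseudo‑equatorial and the slim butynyl arm pseudo‑axial, so the (E)‑crotyl unit gives the anti adduct and the catalyst selects the ketone face, setting C4 (R) and C3 (R) together, while the base‑free medium leaves the acidic α‑sulfonyl CH2 alone; closest known reaction type: chiral 3,3′‑disubstituted‑BINOL‑catalysed allyl‑ and crotylboration of methyl ketones with diisopropoxyboranes.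

**Step 4**
Reactants: 11 neryl acetate
Product: 12 (2Z,6E)‑8‑hydroxy‑3,7‑dimethylocta‑2,6‑dien‑1‑yl acetate
Conditions: SeO2 (10 mol %), t‑BuOOH, salicylic acid (10 mol %), CH2Cl2, 0 °C → rt
Reagents that add atoms: tert‑butyl hydroperoxide CC(C)(C)OO
Why: Catalytic SeO2 allylic oxidation (ene then [2,3] shift) hydroxylates only the (E)‑methyl of the electron‑rich terminal alkene and leaves the acetate‑deactivated Z‑alkene untouched.

**Step 5**
Reactants: 10 (3R,4R)‑3‑methyl‑4‑[(phenylsulfonyl)methyl]oct‑1‑en‑7‑yn‑4‑ol; 12 (2Z,6E)‑8‑hydroxy‑3,7‑dimethylocta‑2,6‑dien‑1‑yl acetate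
Product: 14 (3R,4R,7E,10Z,14E)‑3,7,11,15‑tetramethyl‑4‑[(phenylsulfonyl)methyl]hexadeca‑1,7,10,14‑tetraene‑4,16‑diol, via alkenyldimethylalane 13 (not isolated)
Conditions: AlMe3 (6 eq), Cp2ZrCl2 (0.5 eq), (CH2Cl)2, 0 °C → rt; then 12, Pd(PPh3)4 (5 mol %), THF, rt; aq. Rochelle salt
Reagents that add atoms: trimethylaluminium C[Al](C)C
Why: Negishi Zr‑catalysed syn‑carboalumination gives the (E)‑alkenylalane, and Pd(0)‑catalysed alkenyl–allyl coupling with the allylic acetate forms the skipped diene at the primary terminus with retention of the new E and the neryl Z geometry, both hydroxyls being masked in situ as aluminium alkoxides and the stereocentres not involved.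

**Step 6**
Reactants: 14 (3R,4R,7E,10Z,14E)‑tetraene‑4,16‑diol
Product: 16 (3R,4R,7E,10Z,14E)‑16‑chloro‑3,7,11,15‑tetramethyl‑4‑[(phenylsulfonyl)methyl]hexadeca‑1,7,10,14‑tetraen‑4‑ol, via allylic mesylate 15 (not isolated)
Conditions: MsCl, 2,4,6‑collidine, LiCl, DMF, 0 °C
Reagents that add atoms: lithium chloride [Li+].[Cl-]
Why: Collington–Meyers chlorination (mesylation then SN2 by chloride) converts only the primary allylic alcohol without allylic transposition, the hindered tertiary alcohol being inert.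

**Step 7**
Reactants: 16 allylic chloride
Product: 17 (1R,4E,7Z,11E)‑1‑[(2R)‑but‑3‑en‑2‑yl]‑4,8,12‑trimethyl‑14‑(phenylsulfonyl)cyclotetradeca‑4,7,11‑trien‑1‑ol (both C14 epimers)
Conditions: LDA (2.3 eq), THF–DMPU, −78 → −30 °C, slow addition of 16 (final 0.003 M); AcOH at −78 °C
Reagents that add atoms: none
Why: Intramolecular SN2 alkylation of the α‑sulfonyl carbanion (as alkoxide/carbanion dianion) by the primary allylic chloride under high dilution closes the 14‑membered ring, a classical sulfone macrocyclisation for cembranoid‑type chains; the sulfonyl‑bearing centre forms as a mixture that step 8 erases.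

**Step 8**
Reactants: 17 macrocyclic β‑hydroxy sulfone
Product: 18 (1R,4E,7Z,11E)‑1‑[(2R)‑but‑3‑en‑2‑yl]‑4,8,12‑trimethylcyclotetradeca‑4,7,11‑trien‑1‑ol
Conditions: SmI2 (6 eq), HMPA, THF–MeOH, −78 → −20 °C
Reagents that add atoms: none
Why: Single‑electron reductive desulfonylation cleaves the C–S bond and MeOH protonates the carbanion; a free β‑hydroxyl is a poor leaving group, so Julia‑type elimination is not expected, and isolated alkenes are inert.

**Step 9**
Reactants: 19 prop‑2‑yn‑1‑ol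
Product: 21 (E)‑3‑iodo‑2‑methylprop‑2‑en‑1‑ol, via alkenyldimethylalane 20 (not isolated)
Conditions: AlMe3 (3 eq), Cp2ZrCl2 (25 mol %), CH2Cl2, 0 °C → rt; I2, THF, −30 → 0 °C; aq. NaHCO3
Reagents that add atoms: trimethylaluminium C[Al](C)C; iodine II
Why: Negishi Zr‑catalysed syn‑carboalumination followed by iodinolysis with retention gives the (E)‑iodoalkene.

**Step 10**
Reactants: 18 vinyl macrocycle; 21 (E)‑3‑iodo‑2‑methylprop‑2‑en‑1‑ol
Product: 23 (1R,4E,7Z,11E)‑1‑[(2R,5E)‑7‑hydroxy‑6‑methylhept‑5‑en‑2‑yl]‑4,8,12‑trimethylcyclotetradeca‑4,7,11‑trien‑1‑ol (CNP0178561.1), via B‑alkyl‑9‑BBN borane 22 (not isolated)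
Conditions: 9‑BBN (2.5 eq), THF, 0 °C → rt; then 21, PdCl2(dppf) (5 mol %), AsPh3, 3 M aq. NaOH, THF–DMF, rt
Reagents that add atoms: none
Why: 9‑BBN hydroborates only the monosubstituted vinyl group (anti‑Markovnikov) beside three trisubstituted ring alkenes, and B‑alkyl Suzuki–Miyaura coupling proceeds with retention of the iodide's E geometry without touching either stereocentre.

**Compound list**
1 | methyl pent‑4‑ynoate | C#CCCC(=O)OC | starting material
2 | methyl phenyl sulfone | CS(=O)(=O)c1ccccc1 | starting material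
3 | 1‑(phenylsulfonyl)hex‑5‑yn‑2‑one | C#CCCC(=O)CS(=O)(=O)c1ccccc1 | intermediate
4 | (E)‑but‑2‑ene | C/C=C/C | starting material
5 | triisopropyl borate | CC(C)OB(OC(C)C)OC(C)C | starting material
6 | (E)‑crotylpotassium | C/C=C/C[K] | intermediate (not isolated)
7 | potassium (E)‑crotyl(triisopropoxy)borate | C/C=C/C[B-](OC(C)C)(OC(C)C)OC(C)C.[K+] | intermediate (not isolated)
8 | diisopropyl (E)‑but‑2‑en‑1‑ylboronate | C/C=C/CB(OC(C)C)OC(C)C | intermediate
9 | diisopropyl borate ester of 10 | C#CCC[C@@](OB(OC(C)C)OC(C)C)([C@H](C)C=C)CS(=O)(=O)c1ccccc1 | intermediate (not isolated)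
10 | (3R,4R)‑3‑methyl‑4‑[(phenylsulfonyl)methyl]oct‑1‑en‑7‑yn‑4‑ol | C#CCC[C@@](O)([C@H](C)C=C)CS(=O)(=O)c1ccccc1 | intermediate
11 | neryl acetate | CC(C)=CCC/C(C)=C\COC(C)=O | starting material
12 | (2Z,6E)‑8‑hydroxy‑3,7‑dimethylocta‑2,6‑dien‑1‑yl acetate | OC/C(C)=C/CC/C(C)=C\COC(C)=O | intermediate
13 | (E)‑alkenyldimethylalane of 10 (O–AlMe2 alkoxide) | C[Al](C)/C=C(\C)CC[C@@](O[Al](C)C)([C@H](C)C=C)CS(=O)(=O)c1ccccc1 | intermediate (not isolated)
14 | (3R,4R,7E,10Z,14E)‑3,7,11,15‑tetramethyl‑4‑[(phenylsulfonyl)methyl]hexadeca‑1,7,10,14‑tetraene‑4,16‑diol | OC/C(C)=C/CC/C(C)=C\C/C=C(\C)CC[C@@](O)([C@H](C)C=C)CS(=O)(=O)c1ccccc1 | intermediate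
15 | 16‑O‑methanesulfonate of 14 | CS(=O)(=O)OC/C(C)=C/CC/C(C)=C\C/C=C(\C)CC[C@@](O)([C@H](C)C=C)CS(=O)(=O)c1ccccc1 | intermediate (not isolated)
16 | (3R,4R,7E,10Z,14E)‑16‑chloro‑3,7,11,15‑tetramethyl‑4‑[(phenylsulfonyl)methyl]hexadeca‑1,7,10,14‑tetraen‑4‑ol | ClC/C(C)=C/CC/C(C)=C\C/C=C(\C)CC[C@@](O)([C@H](C)C=C)CS(=O)(=O)c1ccccc1 | intermediate
17 | (1R,4E,7Z,11E)‑1‑[(2R)‑but‑3‑en‑2‑yl]‑4,8,12‑trimethyl‑14‑(phenylsulfonyl)cyclotetradeca‑4,7,11‑trien‑1‑ol (C14 epimers) | C/C1=C/C/C=C(\C)CC[C@@](O)([C@H](C)C=C)C(S(=O)(=O)c2ccccc2)C/C(C)=C/CC1 | intermediate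
18 | (1R,4E,7Z,11E)‑1‑[(2R)‑but‑3‑en‑2‑yl]‑4,8,12‑trimethylcyclotetradeca‑4,7,11‑trien‑1‑ol | C/C1=C/C/C=C(\C)CC[C@@](O)([C@H](C)C=C)CC/C(C)=C/CC1 | intermediate
19 | prop‑2‑yn‑1‑ol | C#CCO | starting material
20 | (E)‑alkenyldimethylalane of 19 (O–AlMe2 alkoxide) | C[Al](C)/C=C(\C)CO[Al](C)C | intermediate (not isolated)
21 | (E)‑3‑iodo‑2‑methylprop‑2‑en‑1‑ol | OC/C(C)=C/I | intermediate
22 | 9‑{(3R)‑3‑[(1R,4E,7Z,11E)‑1‑hydroxy‑4,8,12‑trimethylcyclotetradeca‑4,7,11‑trien‑1‑yl]butyl}‑9‑borabicyclo[3.3.1]nonane | C/C1=C/C/C=C(\C)CC[C@@](O)([C@H](C)CCB2C3CCCC2CCC3)CC/C(C)=C/CC1 | intermediate (not isolated)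
23 | (1R,4E,7Z,11E)‑1‑[(2R,5E)‑7‑hydroxy‑6‑methylhept‑5‑en‑2‑yl]‑4,8,12‑trimethylcyclotetradeca‑4,7,11‑trien‑1‑ol | C/C1=C/C/C=C(\C)CC[C@@](O)([C@H](C)CC/C=C(\C)CO)CC/C(C)=C/CC1 | target

**Step count**
Total: 10 steps. Longest linear sequence: 7 steps (1, 3, 5, 6, 7, 8, 10).

**Three steps most likely to fail**

Step 3 (proposed new crotylboration). The catalyst may not discriminate CH2SO2Ph from the butynyl arm well enough, an uncatalysed background reaction may erode ee, or the acidic ketone may enolise. The fallback uses known, stereospecific chemistry, sets out from 1 and comes back at 10. Ester 1 is converted (MeNHOMe·HCl, i‑PrMgCl) into the Weinreb amide N‑methoxy‑N‑methylpent‑4‑ynamide F1. LiCH2OMOM (from Bu3SnCH2OMOM/n‑BuLi, one extra equivalent for the alkyne C–H) gives the α‑alkoxy ketone 1‑(methoxymethoxy)hex‑5‑yn‑2‑one F2. The Z‑selective Wittig olefination of α‑alkoxy ketones with Ph3P=CHCH3 gives the allyl ether (5Z)‑5‑[(methoxymethoxy)methyl]hept‑5‑en‑1‑yne F3, with CH3 cis to CH2O. HCl/MeOH frees the allylic alcohol (2Z)‑2‑(but‑3‑yn‑1‑yl)but‑2‑en‑1‑ol F4. Sharpless asymmetric epoxidation (Ti(Oi‑Pr)4, L‑(+)‑DIPT, t‑BuOOH) gives the epoxy alcohol [(2S,3R)‑2‑(but‑3‑yn‑1‑yl)‑3‑methyloxiran‑2‑yl]methanol F5. CH2=CHMgBr/CuI opens it at the secondary carbon with inversion to the diol (2R,3R)‑2‑(but‑3‑yn‑1‑yl)‑3‑methylpent‑4‑ene‑1,2‑diol F6; alkene geometry plus inversion fix the relative configuration and the tartrate fixes the absolute one. Selective tosylation gives the primary tosylate F7, K2CO3 closes the terminal epoxide (2R)‑2‑(but‑3‑yn‑1‑yl)‑2‑[(2R)‑but‑3‑en‑2‑yl]oxirane F8, and PhSO2Na opens it at CH2 to give 10.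

Step 5 (carboalumination / alkenyl–allyl coupling). The free hydroxyl of 12, present as an O–Al alkoxide, may compete as a leaving group or quench the alane. The fallback sets out from 10 and 11 and comes back at 14. The alane 13 is coupled under the same Pd(0) catalysis with neryl acetate 11 itself, which has no hydroxyl, to give the tetraenol (3R,4R,7E,10Z)‑3,7,11,15‑tetramethyl‑4‑[(phenylsulfonyl)methyl]hexadeca‑1,7,10,14‑tetraen‑4‑ol F9. The terminal (E)‑methyl group is then hydroxylated late with SeO2/t‑BuOOH, which prefers the gem‑dimethyl alkene terminus, to give 14.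

Step 7 (macrocyclisation). The hindered β‑alkoxy sulfone dianion may alkylate slowly, undergo retro‑aldol cleavage on warming, or oligomerise. The fallback sets out from 10 and 12 and comes back at 17, making the two ring bonds in the opposite order. Alcohol 12 gives the allylic bromide (2Z,6E)‑8‑bromo‑3,7‑dimethylocta‑2,6‑dien‑1‑yl acetate F10 (CBr4, PPh3). Lithiated 10 (LDA, 3.3 eq, −78 °C; alkoxide, acetylide and sulfonyl carbanion) is alkylated intermolecularly by F10 to give the open‑chain sulfone (2Z,6E,10R,11R)‑10‑(but‑3‑yn‑1‑yl)‑10‑hydroxy‑3,7,11‑trimethyl‑9‑(phenylsulfonyl)trideca‑2,6,12‑trien‑1‑yl acetate F11. Water‑accelerated Zr‑catalysed carboalumination at −25 °C gives the alkenyldimethylalane F12, and Pd(PPh3)4 at high dilution closes the ring by intramolecular alkenyl–allyl coupling onto the allylic acetate to give 17.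

**Further compounds**
F1 | step 3 | N‑methoxy‑N‑methylpent‑4‑ynamide | C#CCCC(=O)N(C)OC
F2 | step 3 | 1‑(methoxymethoxy)hex‑5‑yn‑2‑one | C#CCCC(=O)COCOC
F3 | step 3 | (5Z)‑5‑[(methoxymethoxy)methyl]hept‑5‑en‑1‑yne | C/C=C(\COCOC)CCC#C
F4 | step 3 | (2Z)‑2‑(but‑3‑yn‑1‑yl)but‑2‑en‑1‑ol | C/C=C(\CO)CCC#C
F5 | step 3 | [(2S,3R)‑2‑(but‑3‑yn‑1‑yl)‑3‑methyloxiran‑2‑yl]methanol | C#CCC[C@@]1(CO)O[C@@H]1C
F6 | step 3 | (2R,3R)‑2‑(but‑3‑yn‑1‑yl)‑3‑methylpent‑4‑ene‑1,2‑diol | C#CCC[C@@](O)([C@H](C)C=C)CO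
F7 | step 3 | (2R,3R)‑2‑(but‑3‑yn‑1‑yl)‑2‑hydroxy‑3‑methylpent‑4‑en‑1‑yl 4‑methylbenzenesulfonate | C#CCC[C@@](O)([C@H](C)C=C)COS(=O)(=O)c1ccc(C)cc1
F8 | step 3 | (2R)‑2‑(but‑3‑yn‑1‑yl)‑2‑[(2R)‑but‑3‑en‑2‑yl]oxirane | C#CCC[C@@]1([C@H](C)C=C)CO1
F9 | step 5 | (3R,4R,7E,10Z)‑3,7,11,15‑tetramethyl‑4‑[(phenylsulfonyl)methyl]hexadeca‑1,7,10,14‑tetraen‑4‑ol | CC(C)=CCC/C(C)=C\C/C=C(\C)CC[C@@](O)([C@H](C)C=C)CS(=O)(=O)c1ccccc1
F10 | step 7 | (2Z,6E)‑8‑bromo‑3,7‑dimethylocta‑2,6‑dien‑1‑yl acetate | BrC/C(C)=C/CC/C(C)=C\COC(C)=O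
F11 | step 7 | (2Z,6E,10R,11R)‑10‑(but‑3‑yn‑1‑yl)‑10‑hydroxy‑3,7,11‑trimethyl‑9‑(phenylsulfonyl)trideca‑2,6,12‑trien‑1‑yl acetate (C9 epimers) | C#CCC[C@@](O)([C@H](C)C=C)C(S(=O)(=O)c1ccccc1)C/C(C)=C/CC/C(C)=C\COC(C)=O
F12 | step 7 | (E)‑alkenyldimethylalane of F11 (O–AlMe2 alkoxide) | C[Al](C)/C=C(\C)CC[C@@](O[Al](C)C)([C@H](C)C=C)C(S(=O)(=O)c1ccccc1)C/C(C)=C/CC/C(C)=C\COC(C)=O
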